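**Assumptions (one line each)**
- The target is the all-trans aryltetralin (C1-aryl/C2-CH2OH trans, C2/C3 trans). In aryltetralin numbering (C1 = ArCH, C2 and C3 = CH–CH2OH, C4 = CH2) it is (1R,2S,3S), which is (6S,7S,8R) in the IUPAC naphthalen-2-ol name.
- The sense of induction of the new Pd step cannot be predicted in advance; the enantiomer of BINAP is chosen so that the (1R) series is formed.

## Retrosynthetic overview
1. Target ⇐ debenzylation and LiAlH4 reduction of an all-trans dimethyl 1-aryltetralin-2,3-dicarboxylate. C2 and C3 are ester α-carbons and are set thermodynamically against C1, so only C1 needs absolute control.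
2. Key step: the carbocycle (C3–C4 and C1–C2 bonds) is closed by an enantioselective Pd-catalysed formal [4+2] coupling of dimethyl fumarate with an α-aryl-o-xylylene–Pd species, generated from an o-(trimethylsilylmethyl)benzhydryl carbonate.
3. The carbonate ⇐ syringyl-type aryllithium + o-(silylmethyl)benzaldehyde, trapped in situ with ClCO2Me (forms the C1–aryl bond).
4. Three fragments: the aldehyde from p-cresol, the aryl bromide from resorcinol, the dienophile from fumaric acid.
5. Ring order: both benzene rings are purchased; the only ring formed is the tetralin cyclohexane ring (step 12).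

## Route

**Step 1**
Reactants: 1, p-cresol (4-methylphenol)
Product: 2, 2-bromo-4-methylphenol
Conditions: Br2 (1.0 equiv), CH2Cl2, 0 °C
Reagents that add atoms: bromine, BrBr
Why: Electrophilic aromatic bromination of a phenol whose para position is blocked goes ortho to OH, and one equivalent at 0 °C stops at the monobromide.

**Step 2**
Reactants: 2, 2-bromo-4-methylphenol
Product: 3, 2-methoxy-4-methylphenol
Conditions: NaOMe (5 equiv, 25% in MeOH), CuBr (10 mol%), DMF, 110 °C
Reagents that add atoms: sodium methoxide, C[O-].[Na+]
Why: Ullmann-type Cu-catalysed C–O coupling of an aryl bromide with methoxide, which tolerates the free phenol (as phenoxide).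

**Step 3**
Reactants: 3, 2-methoxy-4-methylphenol
Product: 4, 1-(benzyloxy)-2-methoxy-4-methylbenzene
Conditions: BnBr, K2CO3, DMF, 60 °C
Reagents that add atoms: benzyl bromide, BrCc1ccccc1
Why: Williamson etherification; benzyl survives all later base, organolithium, Pd(0) and hydride steps and is removed by hydrogenolysis at the end.

**Step 4**
Reactants: 4, 1-(benzyloxy)-2-methoxy-4-methylbenzene
Product: 5, 5-(benzyloxy)-4-methoxy-2-methylbenzaldehyde
Conditions: POCl3, DMF, 90 °C; then aq. NaOAc
Reagents that add atoms: N,N-dimethylformamide, CN(C)C=O (formyl carbon); water, O (carbonyl oxygen on iminium hydrolysis)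
Why: Vilsmeier–Haack formylation; the site para to OBn is blocked by CH3, so attack occurs para to OMe and ortho to CH3, placing CHO para to OMe as the target requires.

**Step 5**
Reactants: 5, 5-(benzyloxy)-4-methoxy-2-methylbenzaldehyde
Product: 6, 5-(benzyloxy)-4-methoxy-2-[(trimethylsilyl)methyl]benzaldehyde
Conditions: t-BuNH2, 4 Å MS, CH2Cl2, rt; LiTMP, THF, −78 → −15 °C; TMSCl, −78 °C → rt; aq. citric acid, rt (telescoped)
Reagents that add atoms: chlorotrimethylsilane, C[Si](C)(C)Cl
Why: Lateral (benzylic) lithiation of the o-tolualdehyde tert-butylimine gives a delocalised aza-o-xylylene anion that is C-silylated to restore aromaticity, and mild hydrolysis returns the aldehyde.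

**Step 6**
Reactants: 7, resorcinol (benzene-1,3-diol)
Product: 8, 1,3-dimethoxybenzene
Conditions: MeI (2.5 equiv), K2CO3, acetone, reflux
Reagents that add atoms: iodomethane, CI
Why: Exhaustive Williamson O-methylation.

**Step 7**
Reactants: 8, 1,3-dimethoxybenzene
Product: 9, 2,6-dimethoxyphenol
Conditions: n-BuLi, THF, 0 °C → rt; B(OMe)3, −78 °C → rt; H2O2, AcOH, 0 °C → rt
Reagents that add atoms: hydrogen peroxide, OO (phenolic oxygen)
Why: Directed ortho-metalation at C2 between the two methoxy groups, borylation, and oxidation of the aryl borate to the phenol.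

**Step 8**
Reactants: 9, 2,6-dimethoxyphenol
Product: 10, 4-bromo-2,6-dimethoxyphenol
Conditions: NBS (1.0 equiv), CHCl3, −45 °C → rt
Reagents that add atoms: N-bromosuccinimide, O=C1CCC(=O)N1Br
Why: Electrophilic bromination para to the free OH, the strongest director (both ortho positions are occupied); it is done before benzylation for that reason.

**Step 9**
Reactants: 10, 4-bromo-2,6-dimethoxyphenol
Product: 11, 2-(benzyloxy)-5-bromo-1,3-dimethoxybenzene
Conditions: BnBr, K2CO3, DMF, rt
Reagents that add atoms: benzyl bromide, BrCc1ccccc1
Why: Williamson etherification of the hindered phenol in a polar aprotic solvent.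

**Step 10**
Reactants: 12, fumaric acid
Product: 13, dimethyl fumarate
Conditions: MeOH, H2SO4 (cat.), reflux
Reagents that add atoms: methanol, CO
Why: Fischer esterification; the E geometry is retained.

**Step 11**
Reactants: 11, 2-(benzyloxy)-5-bromo-1,3-dimethoxybenzene; 6, 5-(benzyloxy)-4-methoxy-2-[(trimethylsilyl)methyl]benzaldehyde
Product: 14, racemic [4-(benzyloxy)-3,5-dimethoxyphenyl]{5-(benzyloxy)-4-methoxy-2-[(trimethylsilyl)methyl]phenyl}methyl methyl carbonate
Conditions: 11, n-BuLi, THF, −78 °C; add 6, −78 °C; then ClCO2Me, −78 → 0 °C; purify on Et3N-deactivated silica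
Reagents that add atoms: methyl chloroformate, COC(=O)Cl
Why: Br/Li exchange, 1,2-addition of the aryllithium to the aldehyde, and in situ O-acylation of the lithium alkoxide; the carbinol centre is left racemic because it is ionised in step 12.

**Step 12**
Reactants: 14, the benzhydryl methyl carbonate; 13, dimethyl fumarate
Product: 15, dimethyl (1R)-7-(benzyloxy)-1-[4-(benzyloxy)-3,5-dimethoxyphenyl]-6-methoxy-1,2,3,4-tetrahydronaphthalene-2,3-dicarboxylate (2,3-trans; C1 fixed as R; mixture of the 1,2-trans and 1,2-cis diastereomers)
Conditions: [CpPd(η3-C3H5)] (5 mol%), BINAP (6 mol%, the enantiomer that leads to the 1R series), 13 (2 equiv), THF, 50 °C (−CO2, −Me3SiOMe)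
Reagents that add atoms: none
Why: Proposed new method: an enantioselective Pd-catalysed formal [4+2] of an α-aryl-o-xylylene equivalent. Pd(0)/BINAP ionises the racemic benzhydryl carbonate to a cationic η3-benzyl complex; the methoxide released by decarboxylation removes Me3Si from the ortho CH2SiMe3, giving a (BINAP)Pd–(E)-α-aryl-o-xylylene (2-palladaindane ⇌ η3-benzyl/benzyl-anion zwitterion) in which the carbinol stereochemistry is erased and the two faces interconvert by η3–η1–η3 slippage. The chiral bisphosphine therefore selects the face on which the CH2 terminus adds to fumarate (C4–C3) and the resulting enolate closes onto the Pd-bound diarylmethyl carbon (C1–C2), setting C1 (R) under catalyst control while the E-alkene gives 2,3-trans. The closest known chemistry is the achiral Pd-catalysed formal [4+2] cycloaddition of unsubstituted o-(silylmethyl)benzyl carbonates with electron-poor alkenes, together with Pd-catalysed dynamic kinetic asymmetric substitution of secondary benzylic carbonates.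

**Step 13**
Reactants: 15, the (1R)-diester diastereomer mixture
Product: 16, dimethyl (1R,2S,3S)-7-(benzyloxy)-1-[4-(benzyloxy)-3,5-dimethoxyphenyl]-6-methoxy-1,2,3,4-tetrahydronaphthalene-2,3-dicarboxylate (1,2-trans, 2,3-trans)
Conditions: NaOMe (1 equiv), MeOH/THF, 60 °C, N2
Reagents that add atoms: none
Why: Thermodynamic epimerisation through the ester enolates at C2 and C3 funnels all (1R) diastereomers to the all-equatorial trans,trans isomer; C1 has no acidifying group, is not touched, and dictates the absolute configuration of C2 and C3.

**Step 14**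
Reactants: 16, the all-trans diester
Product: 17, [(1R,2S,3S)-7-(benzyloxy)-1-[4-(benzyloxy)-3,5-dimethoxyphenyl]-6-methoxy-1,2,3,4-tetrahydronaphthalene-2,3-diyl]dimethanol
Conditions: LiAlH4, THF, 0 °C → rt
Reagents that add atoms: none
Why: Hydride reduction of both esters to primary alcohols without enolisation, so the three stereocentres are retained; benzyl and methyl ethers are inert.

**Step 15**
Reactants: 17, the bis-benzyl ether diol
Product: 18, (6S,7S,8R)-8-(4-hydroxy-3,5-dimethoxyphenyl)-6,7-bis(hydroxymethyl)-3-methoxy-5,6,7,8-tetrahydronaphthalen-2-ol (target, CID 70697973)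
Conditions: H2 (1 atm), 10% Pd/C, EtOAc/MeOH, rt
Reagents that add atoms: none
Why: Hydrogenolysis of the two aryl benzyl ethers; the diarylmethine C–C bonds, aryl methyl ethers and primary alcohols are stable under these conditions.

## Compound list
1 | p-cresol (4-methylphenol) | Cc1ccc(O)cc1 | starting material
2 | 2-bromo-4-methylphenol | Cc1ccc(O)c(Br)c1 | intermediate
3 | 2-methoxy-4-methylphenol | COc1cc(C)ccc1O | intermediate
4 | 1-(benzyloxy)-2-methoxy-4-methylbenzene | COc1cc(C)ccc1OCc1ccccc1 | intermediate
5 | 5-(benzyloxy)-4-methoxy-2-methylbenzaldehyde | COc1cc(C)c(C=O)cc1OCc1ccccc1 | intermediate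
6 | 5-(benzyloxy)-4-methoxy-2-[(trimethylsilyl)methyl]benzaldehyde | COc1cc(C[Si](C)(C)C)c(C=O)cc1OCc1ccccc1 | intermediate
7 | resorcinol | Oc1cccc(O)c1 | starting material
8 | 1,3-dimethoxybenzene | COc1cccc(OC)c1 | intermediate
9 | 2,6-dimethoxyphenol | COc1cccc(OC)c1O | intermediate
10 | 4-bromo-2,6-dimethoxyphenol | COc1cc(Br)cc(OC)c1O | intermediate
11 | 2-(benzyloxy)-5-bromo-1,3-dimethoxybenzene | COc1cc(Br)cc(OC)c1OCc1ccccc1 | intermediate
12 | fumaric acid | OC(=O)/C=C/C(=O)O | starting material
13 | dimethyl fumarate | COC(=O)/C=C/C(=O)OC | intermediate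
14 | rac-[4-(benzyloxy)-3,5-dimethoxyphenyl]{5-(benzyloxy)-4-methoxy-2-[(trimethylsilyl)methyl]phenyl}methyl methyl carbonate | COC(=O)OC(c1cc(OC)c(OCc2ccccc2)c(OC)c1)c1cc(OCc2ccccc2)c(OC)cc1C[Si](C)(C)C | intermediate
15 | dimethyl (1R)-7-(benzyloxy)-1-[4-(benzyloxy)-3,5-dimethoxyphenyl]-6-methoxytetralin-2,3-dicarboxylate (2,3-trans, C2/C3 diastereomer mixture) | COc1cc2c(cc1OCc1ccccc1)[C@@H](c1cc(OC)c(OCc3ccccc3)c(OC)c1)C(C(=O)OC)C(C(=O)OC)C2 | intermediate
16 | dimethyl (1R,2S,3S)-7-(benzyloxy)-1-[4-(benzyloxy)-3,5-dimethoxyphenyl]-6-methoxytetralin-2,3-dicarboxylate | COc1cc2c(cc1OCc1ccccc1)[C@@H](c1cc(OC)c(OCc3ccccc3)c(OC)c1)[C@H](C(=O)OC)[C@@H](C(=O)OC)C2 | intermediate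
17 | [(1R,2S,3S)-7-(benzyloxy)-1-[4-(benzyloxy)-3,5-dimethoxyphenyl]-6-methoxytetralin-2,3-diyl]dimethanol | COc1cc2c(cc1OCc1ccccc1)[C@@H](c1cc(OC)c(OCc3ccccc3)c(OC)c1)[C@H](CO)[C@@H](CO)C2 | intermediate
18 | (6S,7S,8R)-8-(4-hydroxy-3,5-dimethoxyphenyl)-6,7-bis(hydroxymethyl)-3-methoxy-5,6,7,8-tetrahydronaphthalen-2-ol | COc1cc2c(cc1O)[C@@H](c1cc(OC)c(O)c(OC)c1)[C@H](CO)[C@@H](CO)C2 | target

## Summary
- Total step count: 15
- Longest linear sequence: 10 (steps 1–5, then 11–15); the resorcinol branch (steps 6–9) and the fumarate branch (step 10) run in parallel.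

**Three steps most likely to fail**

1. **Step 12 (proposed new Pd-catalysed enantioselective [4+2]).** The risks are an uncatalysed ionisation/1,4-elimination of the very electron-rich carbonate (racemic background cycloaddition), low ee, or methoxide capture of the π-benzyl intermediate. Fallback (known chemistry): generate the free α-aryl-o-quinodimethane from 14 with CsF in MeCN and run a thermal Diels–Alder with a chiral-auxiliary fumarate diester (for example the bis-lactate or dimenthyl ester), separate the diastereomeric adducts, then continue with steps 13–15 (NaOMe transesterifies and epimerises). If auxiliary control is poor, use 13 and resolve rac-16 on a chiral stationary phase.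

2. **Step 5 (lateral lithiation/silylation).** The risks are competing ring lithiation between the imine and OBn, deprotonation of the benzyl ether, and protodesilylation during imine hydrolysis. Fallback: introduce the CH2SiMe3 group by cross-coupling instead of deprotonation. Ni(dppp)Cl2-catalysed Kumada coupling of Me3SiCH2MgCl with the dimethyl acetal of 2-bromo-5-(benzyloxy)-4-methoxybenzaldehyde, then acetal hydrolysis. The bromoaldehyde is made from catechol by monobenzylation, para-bromination, O-methylation, Br/Li–DMF formylation and ring bromination.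

3. **Step 11 (aryllithium addition and carbonate trapping).** The risks are C→O silyl migration in the lithium alkoxide next to the benzylsilane and solvolysis of the doubly activated benzhydryl carbonate on isolation. Fallback: avoid the lithium alkoxide by converting 11 into the arylboronic acid and adding it to 6 by Rh(I)-catalysed 1,2-addition under near-neutral conditions, isolating the benzhydrol, and acylating with ClCO2Me/pyridine immediately before step 12.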